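**Assumption:** 4-(benzyloxy)-3-methoxybenzaldehyde, methyl vanillate and (4S)-4-benzyl-1,3-oxazolidin-2-one are taken as purchased. The enantiomer of the dirhodium carboxamidate is assigned by analogy with the sense of induction established for simpler allylic diazoacetates and should be confirmed on the first batch.

## Analysis of the target

The target 33 is a sesquilignan. A trans-2-aryl-3-(hydroxymethyl)-7-methoxy-2,3-dihydrobenzofuran (ring A on C2, ring B fused to the dihydrofuran) is joined through a methylene group on C5 to C-alpha of a gamma-butyrolactone, and C-beta of that lactone carries a CH(OH) group bearing ring C. The five stereocentres fall into two clusters that the methylene link insulates from each other. C2 (S) and C3 (R) are trans on the dihydrofuran. Lactone C-alpha (R), C-beta (R) and the carbinol carbon (R) form a contiguous triad, trans on the ring and, in the zigzag CH2O–C-beta–carbinol–ring C, anti between C-alpha and the hydroxyl. Neither cluster can relay its configuration to the other, so each must be made in absolute terms before they are joined.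

The sensitive sites are:
- the benzylic carbinol para to the ring C oxygen (ionisation leads to epimerisation, Friedel–Crafts closure onto C4 or C6 of ring B, and hydrogenolysis);
- the lactone next to that hydroxyl (translactonisation under base);
- the benzylic aryl ether bond C2–O1;
- the two free guaiacyl phenols.

The real difficulty is the acyclic carbinol centre. It lies outside the lactone ring, the electron-rich arene beside it makes every SN1 pathway easy, and a substrate-controlled ketone reduction gives no dependable bias for the R epimer.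

The feature exploited is that C-beta and the carbinol carbon are directly bonded and C-alpha is bonded to C-beta. One extra bond from C-alpha to the carbinol carbon, absent from the target, ties all three atoms into a cyclopropane fused to the lactone, a 3-oxabicyclo[3.1.0]hexan-2-one. One catalytic event fixes the three centres of that bicycle. Heterolysis of the extra bond with inversion at the benzylic carbon then gives the carbinol and returns C-alpha to a CH2 group ready for trans alkylation.

## Retrosynthetic reasoning

**Deprotection (33 from 32 from 31).** The phenols of rings A and C are carried as benzyl ethers and the two hydroxyl groups as tert-butyldimethylsilyl ethers. 33 arises from 32 by hydrogenolysis and 32 from 31 by buffered fluoride. The silyl groups come off first, while the phenols are still masked, because a free para-phenol beside an oxygenated benzylic carbon opens a quinone methide channel under basic fluoride. The last step must then be a mild, neutral hydrogenolysis that spares the benzylic carbinol and the C2–O1 bond.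

**C-alpha–CH2 bond (31 from 11 and 29).** This is the only bond that separates the two stereo-clusters. Cutting it gives the beta-substituted lactone 11 and the benzylic bromide 29, of similar size, each built with its own control element. In the forward sense the lithium enolate 30 of 11 must be alkylated anti to the bulky beta substituent, which sets C-alpha trans. A cut at the aryl–CH2 bond would need a cross-coupling at a carbon beta to a lactone and would give no stereochemical help.

**Carbinol C–O bond and the sacrificial bond (11 from 10 from 9).** The silyl ether 11 comes from the carbinol 10. 10 is viewed as the adduct of an oxygen nucleophile across the C1–C6 bond of the cyclopropane-fused lactone 9. This is preferred to a ketone reduction or an aldol because the carbinol configuration then derives from C6 by one inversion and no enolisable ketone next to C-beta is ever formed. The forward reaction must break only the C1–C6 bond (the one aligned with the lactone carbonyl and carrying ring C), attack C6 from the rear, leave C5 untouched and protonate C1.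

**Cyclopropane (9 from 8).** 9 is cut at C1–C5 and C1–C6 back to the E diazoacetate 8. Both bonds, both rings and all three stereocentres then come from one catalytic carbene transfer. The E geometry becomes the exo position of ring C and, after the inversion, the required anti relation. The forward step has to distinguish the two faces of the alkene.

**Diazoacetate (8 from 6, 4, 3, 1 and 2).** The diazo group is introduced last, through the alkylated hydrazine 7, from the bromoacetate 6 of the allylic alcohol 4. 4 comes from the aldehyde 1 by olefination with 2 to the E ester 3 and reduction. Four routine steps precede the key step, so the risk sits in steps 5 and 6.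

**Bromide (29 from 28, 27 and 26).** The reactive para-alkoxybenzyl bromide 29 is made last from the alcohol 28. The C5 carbon is carried as a methyl ester through 27 and 26 because an ester survives the acidic ring closure, whereas a para-alkoxybenzyl alcohol would not.

**Dihydrofuran C2–O1 bond (26 from 24 through 25).** The benzylic C2–O1 bond is cut because its forward formation by capture of a ring-A-stabilised benzylic cation by the ring B phenol is trans-selective under thermodynamic control. Only C3 then needs absolute control. The configuration of the carbinol in 24 is irrelevant.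

**C2–C3 bond (24 from 23 from 21 and 1).** An auxiliary-controlled aldol between the arylacetyl imide 21 (through its boron enolate 22) and the aldehyde 1 forms the C2–C3 bond and fixes C3. Reductive removal of the auxiliary turns the imide carbonyl into the future CH2OH group.

**Arylacetic arm (21 from 18 and 19; 18 from 16 through 17; 16 from 15, 14, 12 and 13).** The two-carbon arm ortho to the ring B oxygen is installed by an aromatic Claisen rearrangement of the allyl ether 14 of methyl vanillate 12. Only one ortho position is open. The allyl group of 15, after phenol protection to 16, is cleaved oxidatively through the aldehyde 17 to the acid 18. 18 is joined to the auxiliary 19 through the mixed anhydride 20.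

## Alternatives that were turned down

**Alternative 1:** Both substituent bonds of the lactone are cut (carbinol carbon–C-beta and CH2–C-alpha), leaving the chiral butenolide (5R)-5-[(1R,2S,5R)-menthyloxy]furan-2(5H)-one A1, the acyl anion equivalent 2-[4-(benzyloxy)-3-methoxyphenyl]-1,3-dithiane A2 and the bromide 29.
- Forward key step: lithiated A2 adds to C-beta of A1 anti to the menthyloxy group, and the enolate is alkylated in the same flask by 29 anti to the new beta substituent, giving the trans acetal lactone A3. No ring closes.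
- For: it is the most convergent plan. Two C–C bonds and both ring centres arise in one operation of a well-established type. On reliability of the C–C bond formation it is stronger than the chosen route, which contains one step of unproven type.
- Against: the carbinol centre is not addressed. The dithiane must be unmasked to an aryl ketone with thiophilic or oxidising reagents in the presence of three electron-rich arenes and a benzylic aryl ether. The ketone makes C-beta enolisable. Its reduction to the R alcohol rests on substrate control of unpredictable sense. The acetal carbon must also be taken down to CH2 by reductive opening and relactonisation while a second hydroxyl competes for the carboxyl group.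
- Comparison: about five further steps follow the key step of this plan. The chosen strategy derives the carbinol configuration from alkene geometry through a stereospecific bond cleavage and never passes through the ketone.

**Alternative 2:** The C3–C3a bond of the dihydrobenzofuran and the C–O bond of the hydroxymethyl arm are cut, leading to the aryl iodide 2-{4-[(1S)-1-[4-(benzyloxy)-3-methoxyphenyl]prop-2-en-1-yloxy]-3-iodo-5-methoxyphenyl}-1,3-dioxolane A4.
- Forward key step: a tin hydride generates the ring B aryl radical, which closes 5-exo-trig onto the vinyl group. A persistent nitroxide captures the primary radical to give the dihydrobenzofuran A5.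
- For: the dihydrofuran forms under neutral conditions, the trans relation follows from the existing C2 centre, and the oxygenated arm at C3 arrives directly. It would probably reach the dihydrobenzofuran in fewer steps than the aldol sequence used here (steps 8 to 18); on that point it is stronger.
- Against: it solves only the dihydrobenzofuran half and leaves the harder lactone triad open. The ether in A4 is benzylic, allylic and para-alkoxy-activated, so it is prone to ionisation, racemisation and sigmatropic shift. Nitroxide and tin hydride consume each other. The N–O bond must later be cleaved reductively.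
- Comparison: the chosen route pays with a longer, classical fragment synthesis in which C2 is set thermodynamically, and spends its one uncertain step on the triad, which this plan does not touch.

**Alternative 3:** The C3–C3a and O1–C2 bonds are cut at the very end in a biomimetic sense. The partners are the feruloyl imide 4-benzyl-3-[(E)-3-(4-hydroxy-3-methoxyphenyl)prop-2-enoyl]-1,3-oxazolidin-2-one A6 (the enantiomer that favours the required C2 and C3 configurations) and the phenolic lactone (3R,4R)-4-[(R)-[4-(benzyloxy)-3-methoxyphenyl](hydroxy)methyl]-3-(4-hydroxy-3-methoxybenzyl)oxolan-2-one A7.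
- Forward key step: a silver-based one-electron oxidant converts both phenols into radicals. The side-chain carbon of A6 pairs with the ortho carbon of ring B, and the ring B phenol oxygen then adds to the ring A quinone methide to give A8.
- For: it is the shortest endgame, builds the dihydrofuran in one step with inherent trans selectivity and needs no protecting group on ring A. On step count it is clearly stronger.
- Against: cross-coupling competes with homo-coupling of A6. The ring B phenol lacks a conjugated side chain and is the poorer radical partner. The auxiliary is remote from the pairing carbon, so control of C2 and C3 is weak, and the resulting diastereomers of a late, valuable intermediate would be hard to separate. The imide must then be reduced beside the lactone. A7 itself still contains the lactone triad, so the carbinol problem is only moved.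
- Comparison: the chosen strategy assigns a defined control element to every stereocentre and joins the halves by a dependable enolate alkylation.

Key step: step 5

## Route

Step 1
Reactants: 1 4-(benzyloxy)-3-methoxybenzaldehyde; 2 triethyl phosphonoacetate
Product: 3 ethyl (E)-3-[4-(benzyloxy)-3-methoxyphenyl]prop-2-enoate
Conditions: NaH, THF, 0 °C to rt
Reagents that add atoms: none
Why: Horner–Wadsworth–Emmons olefination; the stabilised phosphonate anion gives the E alkene, whose geometry later places ring C exo on the cyclopropane.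

Step 2
Reactants: 3 ethyl (E)-3-[4-(benzyloxy)-3-methoxyphenyl]prop-2-enoate
Product: 4 (E)-3-[4-(benzyloxy)-3-methoxyphenyl]prop-2-en-1-ol
Conditions: i-Bu2AlH (2.5 equiv), CH2Cl2, −78 °C; aq. KNaC4H4O6
Reagents that add atoms: none
Why: 1,2-reduction of an enoate by an aluminium hydride at low temperature; the alkene geometry and the benzyl ether are untouched.

Step 3
Reactants: 4 (E)-3-[4-(benzyloxy)-3-methoxyphenyl]prop-2-en-1-ol; 5 bromoacetyl bromide
Product: 6 (E)-3-[4-(benzyloxy)-3-methoxyphenyl]prop-2-en-1-yl bromoacetate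
Conditions: NaHCO3, MeCN, 0 °C
Reagents that add atoms: none
Why: O-acylation with an acid bromide; the mild insoluble base removes HBr without quaternisation by the bromoacetate and without ionising the electron-rich cinnamyl ester.

Step 4
Reactants: 6 (E)-3-[4-(benzyloxy)-3-methoxyphenyl]prop-2-en-1-yl bromoacetate
Product: 8 (E)-3-[4-(benzyloxy)-3-methoxyphenyl]prop-2-en-1-yl diazoacetate, via alkylated ditosylhydrazine 7 (not isolated)
Conditions: TsNHNHTs, DBU, THF, 0 °C
Reagents that add atoms: N,N'-ditosylhydrazine, Cc1ccc(cc1)S(=O)(=O)NNS(=O)(=O)c1ccc(C)cc1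
Why: Diazoacetate synthesis by the ditosylhydrazine method; the hydrazine anion displaces bromide (SN2) and DBU then expels two sulfinate ions to unveil the diazo group under conditions that spare the allylic ester.

Step 5
Reactants: 8 (E)-3-[4-(benzyloxy)-3-methoxyphenyl]prop-2-en-1-yl diazoacetate
Product: 9 (1S,5R,6R)-6-[4-(benzyloxy)-3-methoxyphenyl]-3-oxabicyclo[3.1.0]hexan-2-one
Conditions: Rh2(4R-MPPIM)4, i.e. Rh2[methyl (4R)-2-oxo-1-(3-phenylpropanoyl)imidazolidine-4-carboxylate]4 (1 mol%), CH2Cl2, reflux, 8 added over 10 h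
Reagents that add atoms: none
Why: The divalent rhodium carboxamidate extrudes N2 from 8 to give an electrophilic rhodium carbenoid that adds in a concerted, asynchronous way across the tethered E alkene; the closest known reaction type is this same intramolecular cyclopropanation of allylic diazoacetates with chiral dirhodium carboxamidates. The carbenoid carbon becomes C1 and bonds to both alkene carbons: the C1–C5 bond closes the lactone as a five-membered ring in an exo mode (C6 stays outside that ring), and the C1–C6 bond closes the three-membered ring in the same event. The three-atom ester tether allows only the cis-fused bicyclo[3.1.0] mode, so C1 is fixed relative to C5 by ring strain. The C5/C6 relation follows stereospecifically from the E alkene, which puts ring C exo, trans to C4. The absolute sense of all three centres is set by the chiral ligand sphere, which leaves one face of the alkene open to the carbenoid; the (4R) ligand is specified by analogy with the sense of induction established for simpler allylic diazoacetates. The step needs enantiofacial selectivity and chemoselectivity for the alkene over carbene dimerisation, aromatic cycloaddition and C–H insertion; slow addition of 8, the low electrophilicity of the carboxamidate carbenoid and the nucleophilic styrene-type alkene secure the latter.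

Step 6
Reactants: 9 (1S,5R,6R)-6-[4-(benzyloxy)-3-methoxyphenyl]-3-oxabicyclo[3.1.0]hexan-2-one
Product: 10 (4R)-4-[(R)-[4-(benzyloxy)-3-methoxyphenyl](hydroxy)methyl]oxolan-2-one
Conditions: Sc(OTf)3 (10 mol%), H2O (10 equiv), CH2Cl2/THF 9:1, −20 to 0 °C
Reagents that add atoms: water, O
Why: Proposed new method: Sc(OTf)3 on the lactone carbonyl polarises the C1–C6 bond, the one cyclopropane bond that overlaps with the carbonyl pi* orbital and carries the electron-releasing ring C at C6, and water attacks C6 from the side opposite C1 (SN2-like homoconjugate addition), inverting C6 to the R carbinol while C5 is untouched and C1 is protonated to CH2; the closest known reaction type is the Lewis-acid-catalysed invertive opening of aryl cyclopropane-1,1-diesters by water or alcohols, extended here to a singly activated bicyclic lactone.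

Step 7
Reactants: 10 (4R)-4-[(R)-[4-(benzyloxy)-3-methoxyphenyl](hydroxy)methyl]oxolan-2-one
Product: 11 (4R)-4-[(R)-[4-(benzyloxy)-3-methoxyphenyl][(tert-butyldimethylsilyl)oxy]methyl]oxolan-2-one
Conditions: TBSOTf, 2,6-lutidine, CH2Cl2, −78 °C
Reagents that add atoms: tert-butyldimethylsilyl trifluoromethanesulfonate, CC(C)(C)[Si](C)(C)OS(=O)(=O)C(F)(F)F
Why: Silylation of a hindered secondary alcohol with a silyl triflate and a hindered base; low temperature and the absence of alkoxide prevent ionisation of the benzylic C–O bond and translactonisation.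

Step 8
Reactants: 12 methyl 4-hydroxy-3-methoxybenzoate (methyl vanillate); 13 allyl bromide
Product: 14 methyl 3-methoxy-4-(prop-2-en-1-yloxy)benzoate
Conditions: K2CO3, acetone, reflux
Reagents that add atoms: none
Why: Williamson ether synthesis on a phenol.

Step 9
Reactants: 14 methyl 3-methoxy-4-(prop-2-en-1-yloxy)benzoate
Product: 15 methyl 4-hydroxy-3-methoxy-5-(prop-2-en-1-yl)benzoate
Conditions: N,N-diethylaniline, 200 °C
Reagents that add atoms: none
Why: Aromatic Claisen rearrangement; one ortho position carries the methoxy group and the para position the ester, so the allyl group can only arrive at the free ortho carbon, the future C3a.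

Step 10
Reactants: 15 methyl 4-hydroxy-3-methoxy-5-(prop-2-en-1-yl)benzoate
Product: 16 methyl 3-methoxy-4-(methoxymethoxy)-5-(prop-2-en-1-yl)benzoate
Conditions: MOMCl, i-Pr2NEt, CH2Cl2, 0 °C to rt
Reagents that add atoms: chloromethyl methyl ether, COCCl
Why: Acetal protection of the hindered phenol; the group tolerates boron enolate and hydride chemistry and is removed by the acid that closes the dihydrofuran.

Step 11
Reactants: 16 methyl 3-methoxy-4-(methoxymethoxy)-5-(prop-2-en-1-yl)benzoate
Product: 18 2-[3-methoxy-5-(methoxycarbonyl)-2-(methoxymethoxy)phenyl]acetic acid, via arylacetaldehyde 17 (not isolated)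
Conditions: O3, MeCN/H2O 9:1, 0 °C; then NaClO2, NaH2PO4, 0 °C to rt
Reagents that add atoms: ozone, [O-][O+]=O; sodium chlorite, [Na+].[O-]Cl=O
Why: Ozonolysis in wet acetonitrile, where water intercepts the carbonyl oxide and gives the aldehyde directly, followed in the same flask by Pinnick-type chlorite oxidation; the terminal alkene reacts faster than the ester-deactivated arene.

Step 12
Reactants: 18 2-[3-methoxy-5-(methoxycarbonyl)-2-(methoxymethoxy)phenyl]acetic acid; 19 (4S)-4-benzyl-1,3-oxazolidin-2-one
Product: 21 methyl 3-{2-[(4S)-4-benzyl-2-oxo-1,3-oxazolidin-3-yl]-2-oxoethyl}-5-methoxy-4-(methoxymethoxy)benzoate, via mixed pivalic anhydride 20 (not isolated)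
Conditions: t-BuCOCl, Et3N, THF, −20 °C; then 19, LiCl, −20 °C to rt
Reagents that add atoms: none
Why: N-acylation of the oxazolidinone through a mixed anhydride activated by LiCl; attack occurs at the less hindered arylacetyl carbonyl and the aryl methyl ester is inert.

Step 13
Reactants: 21 methyl 3-{2-[(4S)-4-benzyl-2-oxo-1,3-oxazolidin-3-yl]-2-oxoethyl}-5-methoxy-4-(methoxymethoxy)benzoate; 1 4-(benzyloxy)-3-methoxybenzaldehyde
Product: 23 methyl 3-[(2S,3S)-1-[(4S)-4-benzyl-2-oxo-1,3-oxazolidin-3-yl]-3-[4-(benzyloxy)-3-methoxyphenyl]-3-hydroxy-1-oxopropan-2-yl]-5-methoxy-4-(methoxymethoxy)benzoate, via dibutylboron Z-enolate 22 (not isolated)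
Conditions: Bu2BOTf, i-Pr2NEt, CH2Cl2, −78 to 0 °C; then 1, −78 to 0 °C; H2O2, pH 7 buffer, MeOH
Reagents that add atoms: none
Why: Evans syn aldol reaction; the Z boron enolate reacts through a closed chair transition state on the enolate face turned away from the benzyl group of the auxiliary, which sets the aryl-bearing carbon (the future C3) as S in the imide and the carbinol syn to it.

Step 14
Reactants: 23 methyl 3-[(2S,3S)-1-[(4S)-4-benzyl-2-oxo-1,3-oxazolidin-3-yl]-3-[4-(benzyloxy)-3-methoxyphenyl]-3-hydroxy-1-oxopropan-2-yl]-5-methoxy-4-(methoxymethoxy)benzoate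
Product: 24 methyl 3-[(1S,2R)-1-[4-(benzyloxy)-3-methoxyphenyl]-1,3-dihydroxypropan-2-yl]-5-methoxy-4-(methoxymethoxy)benzoate
Conditions: LiBH4, H2O (1 equiv), Et2O/THF, 0 °C
Reagents that add atoms: none
Why: Reductive cleavage of the N-acyl oxazolidinone to the primary alcohol; the activated imide is reduced far faster than the electron-rich aryl methyl ester, and the change of descriptor at the aryl-bearing carbon is only a change of priorities.

Step 15
Reactants: 24 methyl 3-[(1S,2R)-1-[4-(benzyloxy)-3-methoxyphenyl]-1,3-dihydroxypropan-2-yl]-5-methoxy-4-(methoxymethoxy)benzoate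
Product: 26 methyl (2S,3R)-2-[4-(benzyloxy)-3-methoxyphenyl]-3-(hydroxymethyl)-7-methoxy-2,3-dihydro-1-benzofuran-5-carboxylate, via free phenol 25 (not isolated)
Conditions: HCl (3 M aq.), MeOH/THF, 50 °C
Reagents that add atoms: none
Why: Acid removes the methoxymethyl group and ionises the benzylic alcohol to a cation stabilised by the para-benzyloxy group of ring A, which the neighbouring phenol captures in a five-membered ring closure (SN1-type cyclodehydration); the closure is reversible, so C2 settles trans to the C3 arm and becomes S whatever the configuration of the carbinol was.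

Step 16
Reactants: 26 methyl (2S,3R)-2-[4-(benzyloxy)-3-methoxyphenyl]-3-(hydroxymethyl)-7-methoxy-2,3-dihydro-1-benzofuran-5-carboxylate
Product: 27 methyl (2S,3R)-2-[4-(benzyloxy)-3-methoxyphenyl]-3-{[(tert-butyldimethylsilyl)oxy]methyl}-7-methoxy-2,3-dihydro-1-benzofuran-5-carboxylate
Conditions: TBSCl, imidazole, DMF, rt
Reagents that add atoms: tert-butyldimethylsilyl chloride, CC(C)(C)[Si](C)(C)Cl
Why: Standard silylation of a primary alcohol.

Step 17
Reactants: 27 methyl (2S,3R)-2-[4-(benzyloxy)-3-methoxyphenyl]-3-{[(tert-butyldimethylsilyl)oxy]methyl}-7-methoxy-2,3-dihydro-1-benzofuran-5-carboxylate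
Product: 28 [(2S,3R)-2-[4-(benzyloxy)-3-methoxyphenyl]-3-{[(tert-butyldimethylsilyl)oxy]methyl}-7-methoxy-2,3-dihydro-1-benzofuran-5-yl]methanol
Conditions: i-Bu2AlH (2.5 equiv), CH2Cl2, −78 to 0 °C
Reagents that add atoms: none
Why: Reduction of an aryl ester to the benzylic alcohol; silyl and benzyl ethers and the benzylic aryl ether are stable to the hydride.

Step 18
Reactants: 28 [(2S,3R)-2-[4-(benzyloxy)-3-methoxyphenyl]-3-{[(tert-butyldimethylsilyl)oxy]methyl}-7-methoxy-2,3-dihydro-1-benzofuran-5-yl]methanol
Product: 29 (2S,3R)-2-[4-(benzyloxy)-3-methoxyphenyl]-5-(bromomethyl)-3-{[(tert-butyldimethylsilyl)oxy]methyl}-7-methoxy-2,3-dihydro-1-benzofuran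
Conditions: CBr4, PPh3, CH2Cl2, 0 °C; used at once
Reagents that add atoms: carbon tetrabromide, BrC(Br)(Br)Br
Why: Appel bromination under neutral conditions; the para-alkoxybenzyl bromide ionises easily and is therefore made last and not stored.

Step 19
Reactants: 11 (4R)-4-[(R)-[4-(benzyloxy)-3-methoxyphenyl][(tert-butyldimethylsilyl)oxy]methyl]oxolan-2-one; 29 (2S,3R)-2-[4-(benzyloxy)-3-methoxyphenyl]-5-(bromomethyl)-3-{[(tert-butyldimethylsilyl)oxy]methyl}-7-methoxy-2,3-dihydro-1-benzofuran
Product: 31 (3R,4R)-4-[(R)-[4-(benzyloxy)-3-methoxyphenyl][(tert-butyldimethylsilyl)oxy]methyl]-3-{[(2S,3R)-2-[4-(benzyloxy)-3-methoxyphenyl]-3-{[(tert-butyldimethylsilyl)oxy]methyl}-7-methoxy-2,3-dihydro-1-benzofuran-5-yl]methyl}oxolan-2-one, via lithium enolate 30 (not isolated)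
Conditions: LiN(SiMe3)2, THF, −78 °C; then 29, DMPU, −78 to −30 °C
Reagents that add atoms: none
Why: Alkylation of a beta-substituted gamma-butyrolactone enolate with a benzylic bromide; the electrophile approaches the planar enolate anti to the bulky beta substituent, which gives the trans lactone with C-alpha R, and the silyloxy group is too poor a leaving group to allow reclosure of the cyclopropane.

Step 20
Reactants: 31 (3R,4R)-4-[(R)-[4-(benzyloxy)-3-methoxyphenyl][(tert-butyldimethylsilyl)oxy]methyl]-3-{[(2S,3R)-2-[4-(benzyloxy)-3-methoxyphenyl]-3-{[(tert-butyldimethylsilyl)oxy]methyl}-7-methoxy-2,3-dihydro-1-benzofuran-5-yl]methyl}oxolan-2-one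
Product: 32 (3R,4R)-4-[(R)-[4-(benzyloxy)-3-methoxyphenyl](hydroxy)methyl]-3-{[(2S,3R)-2-[4-(benzyloxy)-3-methoxyphenyl]-3-(hydroxymethyl)-7-methoxy-2,3-dihydro-1-benzofuran-5-yl]methyl}oxolan-2-one
Conditions: Bu4NF, AcOH, THF, 0 °C to rt
Reagents that add atoms: none
Why: Fluoride-induced cleavage of both silyl ethers; acetic acid buffers the alkoxides so that neither translactonisation nor epimerisation at C-alpha sets in, and the phenols are still benzylated, so no quinone methide can form.

Step 21
Reactants: 32 (3R,4R)-4-[(R)-[4-(benzyloxy)-3-methoxyphenyl](hydroxy)methyl]-3-{[(2S,3R)-2-[4-(benzyloxy)-3-methoxyphenyl]-3-(hydroxymethyl)-7-methoxy-2,3-dihydro-1-benzofuran-5-yl]methyl}oxolan-2-one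
Product: 33 (3R,4R)-4-[(R)-hydroxy(4-hydroxy-3-methoxyphenyl)methyl]-3-{[(2S,3R)-2-(4-hydroxy-3-methoxyphenyl)-3-(hydroxymethyl)-7-methoxy-2,3-dihydro-1-benzofuran-5-yl]methyl}oxolan-2-one
Conditions: H2 (1 atm), Pd/C (10% Pd), EtOAc, rt, stopped at full debenzylation
Reagents that add atoms: none
Why: Hydrogenolysis of aryl benzyl ethers over palladium on carbon; under neutral conditions at ambient pressure the O–CH2Ph bonds cleave much faster than the benzylic carbinol C–O bond or the C2–O1 bond.

## Compound list

1 | 4-(benzyloxy)-3-methoxybenzaldehyde | COc1cc(C=O)ccc1OCc1ccccc1 | starting material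
2 | triethyl phosphonoacetate | CCOC(=O)CP(=O)(OCC)OCC | starting material
3 | ethyl (E)-3-[4-(benzyloxy)-3-methoxyphenyl]prop-2-enoate | CCOC(=O)/C=C/c1ccc(OCc2ccccc2)c(OC)c1 | intermediate
4 | (E)-3-[4-(benzyloxy)-3-methoxyphenyl]prop-2-en-1-ol | COc1cc(/C=C/CO)ccc1OCc1ccccc1 | intermediate
5 | bromoacetyl bromide | BrCC(=O)Br | starting material
6 | (E)-3-[4-(benzyloxy)-3-methoxyphenyl]prop-2-en-1-yl bromoacetate | COc1cc(/C=C/COC(=O)CBr)ccc1OCc1ccccc1 | intermediate
7 | (E)-3-[4-(benzyloxy)-3-methoxyphenyl]prop-2-en-1-yl 2-[1,2-bis(4-methylbenzenesulfonyl)hydrazin-1-yl]acetate | COc1cc(/C=C/COC(=O)CN(NS(=O)(=O)c2ccc(C)cc2)S(=O)(=O)c2ccc(C)cc2)ccc1OCc1ccccc1 | intermediate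
8 | (E)-3-[4-(benzyloxy)-3-methoxyphenyl]prop-2-en-1-yl diazoacetate | COc1cc(/C=C/COC(=O)C=[N+]=[N-])ccc1OCc1ccccc1 | intermediate
9 | (1S,5R,6R)-6-[4-(benzyloxy)-3-methoxyphenyl]-3-oxabicyclo[3.1.0]hexan-2-one | O=C1OC[C@@H]2[C@@H](c3ccc(OCc4ccccc4)c(OC)c3)[C@H]12 | intermediate
10 | (4R)-4-[(R)-[4-(benzyloxy)-3-methoxyphenyl](hydroxy)methyl]oxolan-2-one | O=C1C[C@@H]([C@@H](O)c2ccc(OCc3ccccc3)c(OC)c2)CO1 | intermediate
11 | (4R)-4-[(R)-[4-(benzyloxy)-3-methoxyphenyl][(tert-butyldimethylsilyl)oxy]methyl]oxolan-2-one | O=C1C[C@@H]([C@@H](O[Si](C)(C)C(C)(C)C)c2ccc(OCc3ccccc3)c(OC)c2)CO1 | intermediate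
12 | methyl 4-hydroxy-3-methoxybenzoate | COC(=O)c1ccc(O)c(OC)c1 | starting material
13 | allyl bromide | C=CCBr | starting material
14 | methyl 3-methoxy-4-(prop-2-en-1-yloxy)benzoate | COC(=O)c1ccc(OCC=C)c(OC)c1 | intermediate
15 | methyl 4-hydroxy-3-methoxy-5-(prop-2-en-1-yl)benzoate | COC(=O)c1cc(CC=C)c(O)c(OC)c1 | intermediate
16 | methyl 3-methoxy-4-(methoxymethoxy)-5-(prop-2-en-1-yl)benzoate | COC(=O)c1cc(CC=C)c(OCOC)c(OC)c1 | intermediate
17 | methyl 3-methoxy-4-(methoxymethoxy)-5-(2-oxoethyl)benzoate | COC(=O)c1cc(CC=O)c(OCOC)c(OC)c1 | intermediate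
18 | 2-[3-methoxy-5-(methoxycarbonyl)-2-(methoxymethoxy)phenyl]acetic acid | COC(=O)c1cc(CC(=O)O)c(OCOC)c(OC)c1 | intermediate
19 | (4S)-4-benzyl-1,3-oxazolidin-2-one | O=C1N[C@@H](Cc2ccccc2)CO1 | starting material
20 | 2-[3-methoxy-5-(methoxycarbonyl)-2-(methoxymethoxy)phenyl]acetic 2,2-dimethylpropanoic anhydride | COC(=O)c1cc(CC(=O)OC(=O)C(C)(C)C)c(OCOC)c(OC)c1 | intermediate
21 | methyl 3-{2-[(4S)-4-benzyl-2-oxo-1,3-oxazolidin-3-yl]-2-oxoethyl}-5-methoxy-4-(methoxymethoxy)benzoate | COC(=O)c1cc(CC(=O)N2[C@@H](Cc3ccccc3)COC2=O)c(OCOC)c(OC)c1 | intermediate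
22 | dibutylboron (Z)-enolate of 21 | CCCCB(CCCC)O/C(=C\c1cc(C(=O)OC)cc(OC)c1OCOC)N1[C@@H](Cc2ccccc2)COC1=O | intermediate
23 | methyl 3-[(2S,3S)-1-[(4S)-4-benzyl-2-oxo-1,3-oxazolidin-3-yl]-3-[4-(benzyloxy)-3-methoxyphenyl]-3-hydroxy-1-oxopropan-2-yl]-5-methoxy-4-(methoxymethoxy)benzoate | O=C([C@@H](c1cc(C(=O)OC)cc(OC)c1OCOC)[C@H](O)c1ccc(OCc2ccccc2)c(OC)c1)N1[C@@H](Cc2ccccc2)COC1=O | intermediate
24 | methyl 3-[(1S,2R)-1-[4-(benzyloxy)-3-methoxyphenyl]-1,3-dihydroxypropan-2-yl]-5-methoxy-4-(methoxymethoxy)benzoate | OC[C@@H](c1cc(C(=O)OC)cc(OC)c1OCOC)[C@H](O)c1ccc(OCc2ccccc2)c(OC)c1 | intermediate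
25 | methyl 3-[(1S,2R)-1-[4-(benzyloxy)-3-methoxyphenyl]-1,3-dihydroxypropan-2-yl]-4-hydroxy-5-methoxybenzoate | OC[C@@H](c1cc(C(=O)OC)cc(OC)c1O)[C@H](O)c1ccc(OCc2ccccc2)c(OC)c1 | intermediate
26 | methyl (2S,3R)-2-[4-(benzyloxy)-3-methoxyphenyl]-3-(hydroxymethyl)-7-methoxy-2,3-dihydro-1-benzofuran-5-carboxylate | COc1cc([C@H]2Oc3c(OC)cc(C(=O)OC)cc3[C@@H]2CO)ccc1OCc1ccccc1 | intermediate
27 | methyl (2S,3R)-2-[4-(benzyloxy)-3-methoxyphenyl]-3-{[(tert-butyldimethylsilyl)oxy]methyl}-7-methoxy-2,3-dihydro-1-benzofuran-5-carboxylate | COc1cc([C@H]2Oc3c(OC)cc(C(=O)OC)cc3[C@@H]2CO[Si](C)(C)C(C)(C)C)ccc1OCc1ccccc1 | intermediate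
28 | [(2S,3R)-2-[4-(benzyloxy)-3-methoxyphenyl]-3-{[(tert-butyldimethylsilyl)oxy]methyl}-7-methoxy-2,3-dihydro-1-benzofuran-5-yl]methanol | COc1cc([C@H]2Oc3c(OC)cc(CO)cc3[C@@H]2CO[Si](C)(C)C(C)(C)C)ccc1OCc1ccccc1 | intermediate
29 | (2S,3R)-2-[4-(benzyloxy)-3-methoxyphenyl]-5-(bromomethyl)-3-{[(tert-butyldimethylsilyl)oxy]methyl}-7-methoxy-2,3-dihydro-1-benzofuran | COc1cc([C@H]2Oc3c(OC)cc(CBr)cc3[C@@H]2CO[Si](C)(C)C(C)(C)C)ccc1OCc1ccccc1 | intermediate
30 | lithium enolate of 11 | [Li]OC1=C[C@@H]([C@@H](O[Si](C)(C)C(C)(C)C)c2ccc(OCc3ccccc3)c(OC)c2)CO1 | intermediate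
31 | (3R,4R)-4-[(R)-[4-(benzyloxy)-3-methoxyphenyl][(tert-butyldimethylsilyl)oxy]methyl]-3-{[(2S,3R)-2-[4-(benzyloxy)-3-methoxyphenyl]-3-{[(tert-butyldimethylsilyl)oxy]methyl}-7-methoxy-2,3-dihydro-1-benzofuran-5-yl]methyl}oxolan-2-one | COc1cc([C@H]2Oc3c(OC)cc(C[C@H]4C(=O)OC[C@@H]4[C@@H](O[Si](C)(C)C(C)(C)C)c4ccc(OCc5ccccc5)c(OC)c4)cc3[C@@H]2CO[Si](C)(C)C(C)(C)C)ccc1OCc1ccccc1 | intermediate
32 | (3R,4R)-4-[(R)-[4-(benzyloxy)-3-methoxyphenyl](hydroxy)methyl]-3-{[(2S,3R)-2-[4-(benzyloxy)-3-methoxyphenyl]-3-(hydroxymethyl)-7-methoxy-2,3-dihydro-1-benzofuran-5-yl]methyl}oxolan-2-one | COc1cc([C@H]2Oc3c(OC)cc(C[C@H]4C(=O)OC[C@@H]4[C@@H](O)c4ccc(OCc5ccccc5)c(OC)c4)cc3[C@@H]2CO)ccc1OCc1ccccc1 | intermediate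
33 | (3R,4R)-4-[(R)-hydroxy(4-hydroxy-3-methoxyphenyl)methyl]-3-{[(2S,3R)-2-(4-hydroxy-3-methoxyphenyl)-3-(hydroxymethyl)-7-methoxy-2,3-dihydro-1-benzofuran-5-yl]methyl}oxolan-2-one | COc1cc([C@H]2Oc3c(OC)cc(C[C@H]4C(=O)OC[C@@H]4[C@@H](O)c4ccc(O)c(OC)c4)cc3[C@@H]2CO)ccc1O | target

## Step count and least certain steps

Total step count: 21. Longest linear sequence: 14 steps (steps 8 to 21, from 12 to 33).

**Step 6 (proposed new method).**
- What may go wrong: the C1–C6 bond may ionise to a free benzylic cation stabilised by ring C (SN1) before water arrives. Water then adds from both faces, or the lactone carbonyl oxygen captures the cation and the lactone rearranges. The product carbinol may also re-ionise under the Lewis acid. The para-alkoxy group that makes the opening possible is the same group that endangers its stereospecificity.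
- Fallback (known chemistry; sets out from 4, returns at 11): the cyclopropane is given a second acceptor so that the opening becomes the established diester type. 4 is oxidised with MnO2 to (E)-3-[4-(benzyloxy)-3-methoxyphenyl]prop-2-enal F1. Iminium-catalysed Michael addition and ring closure with dimethyl bromomalonate, using (S)-alpha,alpha-diphenylprolinol trimethylsilyl ether and 2,6-lutidine, gives dimethyl (2S,3R)-2-[4-(benzyloxy)-3-methoxyphenyl]-3-formylcyclopropane-1,1-dicarboxylate F2. NaBH4 reduces the aldehyde and the alcohol lactonises onto the cis ester to give methyl (1S,5R,6S)-6-[4-(benzyloxy)-3-methoxyphenyl]-2-oxo-3-oxabicyclo[3.1.0]hexane-1-carboxylate F3. Sc(OTf)3 or Cu(OTf)2 with water then opens the doubly activated ring with inversion to methyl (4R)-4-[(R)-[4-(benzyloxy)-3-methoxyphenyl](hydroxy)methyl]-2-oxooxolane-3-carboxylate F4. Immediate silylation gives methyl (4R)-4-[(R)-[4-(benzyloxy)-3-methoxyphenyl][(tert-butyldimethylsilyl)oxy]methyl]-2-oxooxolane-3-carboxylate F5. Krapcho demethoxycarbonylation (LiCl, wet DMSO, 140 °C) leads to 11.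

**Step 5 (key step).**
- What may go wrong: facial discrimination may be incomplete because the trans aryl substituent points toward the ligand ester groups. The carbenoid may dimerise or add to an electron-rich arene. The sense of induction assigned by analogy may be the opposite; the antipodal catalyst would then be used.
- Fallback (known chemistry; sets out from 1, returns at 10): C-beta and the carbinol centre are set by an auxiliary-controlled anti aldol. (4R)-4-Benzyl-1,3-oxazolidin-2-one is N-acylated with methyl 4-chloro-4-oxobutanoate (n-BuLi, THF, −78 °C) to methyl 4-[(4R)-4-benzyl-2-oxo-1,3-oxazolidin-3-yl]-4-oxobutanoate F6. The MgCl2-catalysed anti aldol with 1 (Et3N, Me3SiCl, EtOAc), through the chelated enolate, gives methyl (3S,4R)-3-[(4R)-4-benzyl-2-oxo-1,3-oxazolidine-3-carbonyl]-4-[4-(benzyloxy)-3-methoxyphenyl]-4-[(trimethylsilyl)oxy]butanoate F7. LiBH4 reduces the imide and the primary alkoxide closes onto the methyl ester to give (4R)-4-[(R)-[4-(benzyloxy)-3-methoxyphenyl][(trimethylsilyl)oxy]methyl]oxolan-2-one F8. Mild acidic work-up removes the silyl group to give 10.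

**Step 19.**
- What may go wrong: the para-alkoxybenzyl bromide 29 may ionise and decompose before it is captured. The hindered enolate 30 may react slowly, with proton transfer and double alkylation as the consequence.
- Fallback (known chemistry; sets out from 28 and 11, returns at 31): the bond is made by aldol addition and the extra oxygen is removed by a radical. 28 is oxidised with MnO2 to (2S,3R)-2-[4-(benzyloxy)-3-methoxyphenyl]-3-{[(tert-butyldimethylsilyl)oxy]methyl}-7-methoxy-2,3-dihydro-1-benzofuran-5-carbaldehyde F9. Enolate 30 adds to F9 anti to the beta substituent to give (3S,4R)-4-[(R)-[4-(benzyloxy)-3-methoxyphenyl][(tert-butyldimethylsilyl)oxy]methyl]-3-{[(2S,3R)-2-[4-(benzyloxy)-3-methoxyphenyl]-3-{[(tert-butyldimethylsilyl)oxy]methyl}-7-methoxy-2,3-dihydro-1-benzofuran-5-yl](hydroxy)methyl}oxolan-2-one F10, as a mixture at the new carbinol. 1,1'-Thiocarbonyldiimidazole converts F10 into the O-(imidazol-1-ylcarbonothioyl) derivative of that alcohol F11. Barton–McCombie deoxygenation (Bu3SnH, AIBN, toluene, 80 °C) gives 31.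

**Step 21.**
- What may go wrong: once ring C is a free para-hydroxyphenyl group, the benzylic carbinol C–O bond (and, less readily, the C2–O1 bond) may be hydrogenolysed further.
- Fallback (sets out from 31, returns at 33): the order of deprotection is reversed so that the carbinol is still a hindered silyl ether during hydrogenation. Hydrogenolysis of 31 (H2, Pd/C, EtOAc) gives (3R,4R)-4-[(R)-[(tert-butyldimethylsilyl)oxy](4-hydroxy-3-methoxyphenyl)methyl]-3-{[(2S,3R)-3-{[(tert-butyldimethylsilyl)oxy]methyl}-2-(4-hydroxy-3-methoxyphenyl)-7-methoxy-2,3-dihydro-1-benzofuran-5-yl]methyl}oxolan-2-one F12. The silyl groups are then removed with the weakly acidic Et3N·3HF in MeCN, which avoids phenoxide formation, to give 33.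

## Further compounds

F1 | step 6 | (E)-3-[4-(benzyloxy)-3-methoxyphenyl]prop-2-enal | COc1cc(/C=C/C=O)ccc1OCc1ccccc1
F2 | step 6 | dimethyl (2S,3R)-2-[4-(benzyloxy)-3-methoxyphenyl]-3-formylcyclopropane-1,1-dicarboxylate | O=C[C@@H]1[C@@H](c2ccc(OCc3ccccc3)c(OC)c2)C1(C(=O)OC)C(=O)OC
F3 | step 6 | methyl (1S,5R,6S)-6-[4-(benzyloxy)-3-methoxyphenyl]-2-oxo-3-oxabicyclo[3.1.0]hexane-1-carboxylate | O=C1OC[C@@H]2[C@@H](c3ccc(OCc4ccccc4)c(OC)c3)[C@]12C(=O)OC
F4 | step 6 | methyl (4R)-4-[(R)-[4-(benzyloxy)-3-methoxyphenyl](hydroxy)methyl]-2-oxooxolane-3-carboxylate (both C3 epimers) | COC(=O)C1C(=O)OC[C@@H]1[C@@H](O)c1ccc(OCc2ccccc2)c(OC)c1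
F5 | step 6 | methyl (4R)-4-[(R)-[4-(benzyloxy)-3-methoxyphenyl][(tert-butyldimethylsilyl)oxy]methyl]-2-oxooxolane-3-carboxylate (both C3 epimers) | COC(=O)C1C(=O)OC[C@@H]1[C@@H](O[Si](C)(C)C(C)(C)C)c1ccc(OCc2ccccc2)c(OC)c1
F6 | step 5 | methyl 4-[(4R)-4-benzyl-2-oxo-1,3-oxazolidin-3-yl]-4-oxobutanoate | COC(=O)CCC(=O)N1[C@H](Cc2ccccc2)COC1=O
F7 | step 5 | methyl (3S,4R)-3-[(4R)-4-benzyl-2-oxo-1,3-oxazolidine-3-carbonyl]-4-[4-(benzyloxy)-3-methoxyphenyl]-4-[(trimethylsilyl)oxy]butanoate | O=C([C@@H](CC(=O)OC)[C@@H](O[Si](C)(C)C)c1ccc(OCc2ccccc2)c(OC)c1)N1[C@H](Cc2ccccc2)COC1=O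
F8 | step 5 | (4R)-4-[(R)-[4-(benzyloxy)-3-methoxyphenyl][(trimethylsilyl)oxy]methyl]oxolan-2-one | O=C1C[C@@H]([C@@H](O[Si](C)(C)C)c2ccc(OCc3ccccc3)c(OC)c2)CO1
F9 | step 19 | (2S,3R)-2-[4-(benzyloxy)-3-methoxyphenyl]-3-{[(tert-butyldimethylsilyl)oxy]methyl}-7-methoxy-2,3-dihydro-1-benzofuran-5-carbaldehyde | COc1cc([C@H]2Oc3c(OC)cc(C=O)cc3[C@@H]2CO[Si](C)(C)C(C)(C)C)ccc1OCc1ccccc1
F10 | step 19 | (3S,4R)-4-[(R)-[4-(benzyloxy)-3-methoxyphenyl][(tert-butyldimethylsilyl)oxy]methyl]-3-{[(2S,3R)-2-[4-(benzyloxy)-3-methoxyphenyl]-3-{[(tert-butyldimethylsilyl)oxy]methyl}-7-methoxy-2,3-dihydro-1-benzofuran-5-yl](hydroxy)methyl}oxolan-2-one (both carbinol epimers) | COc1cc([C@H]2Oc3c(OC)cc(C(O)[C@H]4C(=O)OC[C@@H]4[C@@H](O[Si](C)(C)C(C)(C)C)c4ccc(OCc5ccccc5)c(OC)c4)cc3[C@@H]2CO[Si](C)(C)C(C)(C)C)ccc1OCc1ccccc1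
F11 | step 19 | O-(imidazol-1-ylcarbonothioyl) derivative of F10 | COc1cc([C@H]2Oc3c(OC)cc(C(OC(=S)n4ccnc4)[C@H]4C(=O)OC[C@@H]4[C@@H](O[Si](C)(C)C(C)(C)C)c4ccc(OCc5ccccc5)c(OC)c4)cc3[C@@H]2CO[Si](C)(C)C(C)(C)C)ccc1OCc1ccccc1
F12 | step 21 | (3R,4R)-4-[(R)-[(tert-butyldimethylsilyl)oxy](4-hydroxy-3-methoxyphenyl)methyl]-3-{[(2S,3R)-3-{[(tert-butyldimethylsilyl)oxy]methyl}-2-(4-hydroxy-3-methoxyphenyl)-7-methoxy-2,3-dihydro-1-benzofuran-5-yl]methyl}oxolan-2-one | COc1cc([C@H]2Oc3c(OC)cc(C[C@H]4C(=O)OC[C@@H]4[C@@H](O[Si](C)(C)C(C)(C)C)c4ccc(O)c(OC)c4)cc3[C@@H]2CO[Si](C)(C)C(C)(C)C)ccc1O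
A1 | alternative 1 | (5R)-5-[(1R,2S,5R)-menthyloxy]furan-2(5H)-one | O=C1C=C[C@H](O[C@@H]2C[C@H](C)CC[C@H]2C(C)C)O1
A2 | alternative 1 | 2-[4-(benzyloxy)-3-methoxyphenyl]-1,3-dithiane | COc1cc(C2SCCCS2)ccc1OCc1ccccc1
A3 | alternative 1 | trans-alpha,beta-disubstituted menthyl acetal lactone with the dithiane at the carbinol carbon | COc1cc([C@H]2Oc3c(OC)cc(C[C@H]4C(=O)O[C@@H](O[C@@H]5C[C@H](C)CC[C@H]5C(C)C)[C@@H]4C4(SCCCS4)c4ccc(OCc5ccccc5)c(OC)c4)cc3[C@@H]2CO[Si](C)(C)C(C)(C)C)ccc1OCc1ccccc1
A4 | alternative 2 | 2-{4-[(1S)-1-[4-(benzyloxy)-3-methoxyphenyl]prop-2-en-1-yloxy]-3-iodo-5-methoxyphenyl}-1,3-dioxolane | COc1cc(C2OCCO2)cc(I)c1O[C@@H](C=C)c1ccc(OCc2ccccc2)c(OC)c1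
A5 | alternative 2 | (2S,3R)-2-[4-(benzyloxy)-3-methoxyphenyl]-5-(1,3-dioxolan-2-yl)-7-methoxy-3-{[(2,2,6,6-tetramethylpiperidin-1-yl)oxy]methyl}-2,3-dihydro-1-benzofuran | COc1cc([C@H]2Oc3c(OC)cc(C4OCCO4)cc3[C@@H]2CON2C(C)(C)CCCC2(C)C)ccc1OCc1ccccc1
A6 | alternative 3 | 4-benzyl-3-[(E)-3-(4-hydroxy-3-methoxyphenyl)prop-2-enoyl]-1,3-oxazolidin-2-one (one enantiomer; auxiliary stereochemistry not shown here or in A8) | COc1cc(/C=C/C(=O)N2C(Cc3ccccc3)COC2=O)ccc1O
A7 | alternative 3 | (3R,4R)-4-[(R)-[4-(benzyloxy)-3-methoxyphenyl](hydroxy)methyl]-3-(4-hydroxy-3-methoxybenzyl)oxolan-2-one | COc1cc(C[C@H]2C(=O)OC[C@@H]2[C@@H](O)c2ccc(OCc3ccccc3)c(OC)c2)ccc1O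
A8 | alternative 3 | trans-dihydrobenzofuran of the full skeleton with the C3 acyl oxazolidinone and ring C O-benzyl | COc1cc([C@H]2Oc3c(OC)cc(C[C@H]4C(=O)OC[C@@H]4[C@@H](O)c4ccc(OCc5ccccc5)c(OC)c4)cc3[C@@H]2C(=O)N2C(Cc3ccccc3)COC2=O)ccc1O
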